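## Retrosynthetic overview

1. The target comes from CBS reduction of a C7′ enone, which comes from a Dauben oxidative 1,3-transposition of a tertiary allylic alcohol. That alcohol is made by 1,2-addition of a primary Grignard reagent (left half, both linker carbons attached) to the ketone of a cis-hydroazulenone (right half).
2. Key C–C bond (C1′–C8a′) of the right half: the samarium ketyl of a side-chain methyl ketone adds to the δ-carbon of a cyclohepta-2,4-dienone, joining two carbons that are both normally electrophilic. This closes the cyclopentanol and leaves the enone carbonyl as the coupling handle.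
3. The cycloheptadienone comes from 2-methylcyclohexenone by asymmetric conjugate addition/methylation, one-carbon ring expansion, methylation, dehydrogenation and Wacker oxidation.
4. Left half: methyl addition to a cyclohexanone that is formed together with the oxepane in one Lewis-acid cascade of an all-(R) bis-epoxide ending in a silyl dienol ether. The bis-epoxide comes from geranyl bromide by amide alkylation and Shi epoxidation.
5. Ring order: on the right the seven-membered ring, then the cyclopentane; on the left oxepane and cyclohexane in a single step; then fragment union, acetate, transposition and the allylic alcohol last.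

In step 1 the enantiomer of the ferrocenyl diphosphine that gives the (S)-ketone 4 is fixed in a first screen.

## Route

Step 1
Reactants: 1 2-methylcyclohex-2-en-1-one; 2 but-3-en-1-ylmagnesium bromide
Product: 4 (S)-3-(but-3-en-1-yl)-2,2-dimethylcyclohexan-1-one, via magnesium enolate 3 (not isolated)
Conditions: CuBr·SMe2 (5 mol %), 1-[2-(diphenylphosphino)ferrocenyl]ethyldicyclohexylphosphine (Josiphos, 6 mol %, whichever enantiomer gives 3S), t-BuOMe, −78 °C; then MeI, DMPU, −78 → 0 °C
Reagents that add atoms: iodomethane, CI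
Why: Copper-catalysed asymmetric conjugate addition of the Grignard reagent sets C3 as S by ligand control, and C-methylation of the regiodefined magnesium enolate in the same flask builds the gem-dimethyl group next to it.

Step 2
Reactants: 4 (S)-3-(but-3-en-1-yl)-2,2-dimethylcyclohexan-1-one
Product: 6 (S)-3-(but-3-en-1-yl)-2,2-dimethylcycloheptan-1-one, via alpha-silyl ketone 5 (not isolated)
Conditions: Me3SiCHN2, BF3·OEt2, CH2Cl2, −78 → −20 °C; then 1 M HCl, THF, 25 °C
Reagents that add atoms: trimethylsilyldiazomethane, C[Si](C)(C)C=[N+]=[N-]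
Why: Lewis-acid-promoted diazoalkane homologation of a ketone (one-carbon ring expansion) in which the CH2 carbon migrates in preference to the quaternary carbon, so the new carbon enters on the unhindered side; the C–Si bond is then cleaved by acid and the stereocentre is not touched.

Step 3
Reactants: 6 (S)-3-(but-3-en-1-yl)-2,2-dimethylcycloheptan-1-one
Product: 8 (3S)-3-(but-3-en-1-yl)-2,2,7-trimethylcycloheptan-1-one as a mixture of C7 epimers, via lithium enolate 7 (not isolated)
Conditions: LiN(i-Pr)2, THF, −78 °C; then MeI, −78 → 0 °C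
Reagents that add atoms: iodomethane, CI
Why: Enolate alkylation that can only occur at C7 because C2 is quaternary; the new C7 centre becomes sp2 in step 4 and need not be controlled.

Step 4
Reactants: 8 (3S)-3-(but-3-en-1-yl)-2,2,7-trimethylcycloheptan-1-one
Product: 10 (R)-6-(but-3-en-1-yl)-2,7,7-trimethylcyclohepta-2,4-dien-1-one, via cycloheptenone 9 (not isolated)
Conditions: 2-iodoxybenzoic acid (IBX, 4 equiv), DMSO/fluorobenzene, 80 °C
Reagents that add atoms: none
Why: IBX dehydrogenation of a ketone through its enol and then its dienol (Nicolaou dehydrogenation); the quaternary C7 blocks the other side, so unsaturation can only extend linearly to the 2,4-dienone, and C6 keeps its configuration (the descriptor changes to R only through the priority rules).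

Step 5
Reactants: 10 (R)-6-(but-3-en-1-yl)-2,7,7-trimethylcyclohepta-2,4-dien-1-one
Product: 11 (R)-2,7,7-trimethyl-6-(3-oxobutyl)cyclohepta-2,4-dien-1-one
Conditions: PdCl2 (10 mol %), CuCl, O2 (1 atm), DMF/H2O 7:1, 25 °C
Reagents that add atoms: water, O
Why: Tsuji–Wacker oxidation, Markovnikov hydroxypalladation of the only terminal alkene; the conjugated ring alkenes do not react and no base is present that could epimerise C6.

Step 6
Reactants: 11 (R)-2,7,7-trimethyl-6-(3-oxobutyl)cyclohepta-2,4-dien-1-one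
Product: 13 (1R,3aR,8aR)-1-hydroxy-1,4,4,6-tetramethyl-2,3,3a,4,8,8a-hexahydroazulen-5(1H)-one, via samarium dienolate 12 (not isolated)
Conditions: SmI2 (2.5 equiv), HMPA, THF, −78 → 0 °C; aq NH4Cl; then DBU (cat.), CH2Cl2, 25 °C
Reagents that add atoms: none
Why: Proposed new method: a vinylogous ketyl–olefin cyclisation in which the samarium ketyl of the methyl ketone (or, equivalently, the δ-carbon of the reduced dienone) closes 5-exo onto C5 of the dienone, the only alkene carbon within reach of a five-membered transition state, giving a delocalised dienolate; the tether delivers to the face it sits on (cis ring fusion, 8aR) and the bulky O–Sm group points away from the seven-membered ring so the hydroxyl ends anti to C8 (1R); the closest known reaction is the SmI2 5-exo ketyl–enone cyclisation with its usual anti selectivity.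

Step 7
Reactants: 14 geranyl bromide; 15 N-methoxy-N-methylacetamide
Product: 17 (4E)-N-methoxy-N,5,9-trimethyldeca-4,8-dienamide, via amide enolate 16 (not isolated)
Conditions: 15, LiN(i-Pr)2, THF, −78 °C; then 14, −78 → −40 °C
Reagents that add atoms: none
Why: Alkylation of a Weinreb amide enolate by SN2 displacement of the allylic bromide; the E geometry of the geranyl unit is carried over.

Step 8
Reactants: 17 (4E)-N-methoxy-N,5,9-trimethyldeca-4,8-dienamide
Product: 19 (4R,5R,8R)-4,5:8,9-diepoxy-N-methoxy-N,5,9-trimethyldecanamide, via monoepoxide 18 (not isolated)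
Conditions: 1,2:4,5-di-O-isopropylidene-β-D-erythro-2,3-hexodiulo-2,6-pyranose (Shi ketone, 30 mol % per alkene), KHSO5 (as 2KHSO5·KHSO4·K2SO4), K2CO3, Bu4NHSO4, MeCN/CH2(OMe)2, aq Na2B4O7 buffer, 0 °C
Reagents that add atoms: potassium peroxymonosulfate, [K+].[O-]S(=O)(=O)OO
Why: Shi asymmetric epoxidation; the dioxirane of the D-fructose-derived ketone epoxidises both trisubstituted alkenes through the spiro transition state and gives the R configuration at C4, C5 and C8 by reagent control.

Step 9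
Reactants: 19 (4R,5R,8R)-4,5:8,9-diepoxy-N-methoxy-N,5,9-trimethyldecanamide; 20 allylmagnesium bromide
Product: 22 (7R,8R,11R)-7,8:11,12-diepoxy-8,12-dimethyltridec-1-en-4-one, via magnesium chelate 21 (not isolated)
Conditions: 20 (1.3 equiv), THF, −78 °C; aq NH4Cl, 0 °C
Reagents that add atoms: none
Why: Weinreb ketone synthesis; the chelated tetrahedral adduct prevents over-addition and the hindered trisubstituted epoxides are not opened at −78 °C.

Step 10
Reactants: 22 (7R,8R,11R)-7,8:11,12-diepoxy-8,12-dimethyltridec-1-en-4-one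
Product: 24 (3Z,7R,8R,11R)-4-[(tert-butyldimethylsilyl)oxy]-7,8:11,12-diepoxy-8,12-dimethyltrideca-1,3-diene, via potassium dienolate 23 (not isolated)
Conditions: KN(SiMe3)2, THF, −78 °C; then t-BuMe2SiCl, DMPU, −78 → 0 °C
Reagents that add atoms: tert-butyldimethylsilyl chloride, CC(C)(C)[Si](C)(C)Cl
Why: Regioselective enolisation at the doubly activated C3 methylene (allylic and α to the ketone) followed by O-silylation, which fixes the position of the nucleophilic carbon for the cascade.

Step 11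
Reactants: 24 (3Z,7R,8R,11R)-4-[(tert-butyldimethylsilyl)oxy]-7,8:11,12-diepoxy-8,12-dimethyltrideca-1,3-diene
Product: 26 (3R,5aR,6R,9aR)-6-ethenyl-3-hydroxy-2,2,5a-trimethyloctahydro-1-benzoxepin-7(2H)-one, via trimethylsilyl ether 25 (not isolated)
Conditions: Me3SiOTf (1.2 equiv), 2,6-di-tert-butyl-4-methylpyridine, CH2Cl2, −78 °C; then citric acid, MeOH, 0 °C
Reagents that add atoms: none
Why: Tandem epoxide-opening oxa-/carbacyclisation ended by an enol silane: silylation of the terminal epoxide lets the neighbouring epoxide oxygen open it at the tertiary carbon, and the bicyclic epoxonium ion is opened anti at its tertiary carbon by C3 of the dienol ether through a chair (only the six-membered closure is possible), giving the trans-fused oxepane–cyclohexanone with C3, C5a and C9a fixed by the epoxides and the vinyl group equatorial, its stable position α to the ketone.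

Step 12
Reactants: 26 (3R,5aR,6R,9aR)-6-ethenyl-3-hydroxy-2,2,5a-trimethyloctahydro-1-benzoxepin-7(2H)-one
Product: 27 (3R,5aR,6R,7S,9aR)-6-ethenyl-2,2,5a,7-tetramethyldecahydro-1-benzoxepine-3,7-diol
Conditions: MeLi (3 equiv), CeCl3, THF, −78 °C
Reagents that add atoms: methyllithium, [Li]C
Why: 1,2-addition of a non-basic organocerium reagent (no enolisation of the α-vinyl ketone); the axial 5a-methyl blocks axial attack, so methyl enters equatorially and the new hydroxyl is axial and cis to the vinyl group (7S).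

Step 13
Reactants: 27 (3R,5aR,6R,7S,9aR)-6-ethenyl-2,2,5a,7-tetramethyldecahydro-1-benzoxepine-3,7-diol; 13 (1R,3aR,8aR)-1-hydroxy-1,4,4,6-tetramethyl-2,3,3a,4,8,8a-hexahydroazulen-5(1H)-one
Product: 29 (3R,5aR,6R,7S,9aR)-6-{2-[(1R,3aR,8aR)-1,5-dihydroxy-1,4,4,6-tetramethyl-1,2,3,3a,4,5,8,8a-octahydroazulen-5-yl]ethyl}-2,2,5a,7-tetramethyldecahydro-1-benzoxepine-3,7-diol (C5′ configuration not controlled), via Grignard reagent 28 (not isolated)
Conditions: 27, i-BuMgBr (4.0 equiv), Cp2TiCl2 (10 mol %), Et2O, 25 °C; then LaCl3·2LiCl, THF, 0 °C; then 13 (0.9 equiv), −20 → 25 °C; aq NH4Cl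
Reagents that add atoms: none
Why: Titanocene-catalysed hydromagnesiation turns the terminal alkene into the primary Grignard reagent (the hydroxyls sit as magnesium alkoxides and there is no leaving group that could close a tetrahydrofuran), the remaining i-BuMgBr deprotonates the hydroxyl of 13, and lanthanum-promoted 1,2-addition to the hindered enone carbonyl joins the fragments; the new carbinol centre is erased in step 15.

Step 14
Reactants: 29 the tetraol from step 13
Product: 30 (3R,5aR,6R,7S,9aR)-6-{2-[(1R,3aR,8aR)-1,5-dihydroxy-1,4,4,6-tetramethyl-1,2,3,3a,4,5,8,8a-octahydroazulen-5-yl]ethyl}-7-hydroxy-2,2,5a,7-tetramethyldecahydro-1-benzoxepin-3-yl acetate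
Conditions: Ac2O, pyridine, DMAP (cat.), CH2Cl2, 0 °C
Reagents that add atoms: acetic anhydride, CC(=O)OC(C)=O
Why: Selective esterification; only the secondary 3-hydroxyl is acylated, the three tertiary alcohols do not react under these conditions, and the acetate also protects C3 from the oxidant of step 15.

Step 15
Reactants: 30 the 3-acetate from step 14
Product: 31 (3R,5aR,6R,7S,9aR)-7-hydroxy-6-{2-[(1R,3aR,8aR)-1-hydroxy-1,4,4,6-tetramethyl-7-oxo-1,2,3,3a,4,7,8,8a-octahydroazulen-5-yl]ethyl}-2,2,5a,7-tetramethyldecahydro-1-benzoxepin-3-yl acetate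
Conditions: pyridinium chlorochromate (4 equiv), 4 Å molecular sieves, CH2Cl2, 25 °C
Reagents that add atoms: pyridinium chlorochromate, [O-][Cr](=O)(=O)Cl.c1cc[nH+]cc1
Why: Dauben oxidative 1,3-transposition: the tertiary allylic chromate ester shifts [3,3] to the secondary allylic position and is oxidised there, giving the tetrasubstituted enone; the acetate and the non-allylic tertiary alcohols survive.

Step 16
Reactants: 31 the enone from step 15
Product: 32 (3R,5aR,6R,7S,9aR)-6-{2-[(1R,3aR,7R,8aR)-1,7-dihydroxy-1,4,4,6-tetramethyl-1,2,3,3a,4,7,8,8a-octahydroazulen-5-yl]ethyl}-7-hydroxy-2,2,5a,7-tetramethyldecahydro-1-benzoxepin-3-yl acetate (CNP0157376.1)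
Conditions: (S)-1-methyl-3,3-diphenyltetrahydro-1H,3H-pyrrolo[1,2-c][1,3,2]oxazaborole ((S)-Me-CBS, 1 equiv), catecholborane, toluene, −78 °C; MeOH, then pH 7 buffer
Reagents that add atoms: none
Why: Corey–Bakshi–Shibata reduction; with the C(Me)=C arm as the large substituent the (S)-catalyst delivers hydride to the face that gives the 7′R allylic alcohol (reagent control, same sense as acetophenone to the R alcohol), and the acetate is not reduced at −78 °C.

## Compound list

1 | 2-methylcyclohex-2-en-1-one | CC1=CCCCC1=O | starting material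
2 | but-3-en-1-ylmagnesium bromide | C=CCC[Mg]Br | starting material
3 | bromomagnesium (S)-3-(but-3-en-1-yl)-2-methylcyclohex-1-en-1-olate | Br[Mg]OC1=C(C)[C@H](CCC=C)CCC1 | intermediate (not isolated)
4 | (S)-3-(but-3-en-1-yl)-2,2-dimethylcyclohexan-1-one | O=C1CCC[C@@H](CCC=C)C1(C)C | intermediate
5 | (3S)-3-(but-3-en-1-yl)-2,2-dimethyl-7-(trimethylsilyl)cycloheptan-1-one, C7 epimers | O=C1C([Si](C)(C)C)CCC[C@@H](CCC=C)C1(C)C | intermediate (not isolated)
6 | (S)-3-(but-3-en-1-yl)-2,2-dimethylcycloheptan-1-one | O=C1CCCC[C@@H](CCC=C)C1(C)C | intermediate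
7 | lithium (S)-6-(but-3-en-1-yl)-7,7-dimethylcyclohept-1-en-1-olate | [Li]OC1=CCCC[C@@H](CCC=C)C1(C)C | intermediate (not isolated)
8 | (3S)-3-(but-3-en-1-yl)-2,2,7-trimethylcycloheptan-1-one, C7 epimers | O=C1C(C)CCC[C@@H](CCC=C)C1(C)C | intermediate
9 | (R)-6-(but-3-en-1-yl)-2,7,7-trimethylcyclohept-2-en-1-one | O=C1C(C)=CCC[C@@H](CCC=C)C1(C)C | intermediate (not isolated)
10 | (R)-6-(but-3-en-1-yl)-2,7,7-trimethylcyclohepta-2,4-dien-1-one | O=C1C(C)=CC=C[C@@H](CCC=C)C1(C)C | intermediate
11 | (R)-2,7,7-trimethyl-6-(3-oxobutyl)cyclohepta-2,4-dien-1-one | O=C1C(C)=CC=C[C@@H](CCC(C)=O)C1(C)C | intermediate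
12 | bis(diiodosamarium) dienolate–alkoxide of 13 (trivalent samarium) | I[Sm](I)OC1=C(C)C=C[C@@H]2[C@@H](CC[C@@]2(C)O[Sm](I)I)C1(C)C | intermediate (not isolated)
13 | (1R,3aR,8aR)-1-hydroxy-1,4,4,6-tetramethyl-2,3,3a,4,8,8a-hexahydroazulen-5(1H)-one | O=C1C(C)=CC[C@@H]2[C@@H](CC[C@@]2(C)O)C1(C)C | intermediate
14 | geranyl bromide, (2E)-1-bromo-3,7-dimethylocta-2,6-diene | CC(C)=CCC/C(C)=C/CBr | starting material
15 | N-methoxy-N-methylacetamide | CC(=O)N(C)OC | starting material
16 | lithium 1-[methoxy(methyl)amino]ethen-1-olate | [Li]OC(=C)N(C)OC | intermediate (not isolated)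
17 | (4E)-N-methoxy-N,5,9-trimethyldeca-4,8-dienamide | CON(C)C(=O)CC/C=C(\C)CCC=C(C)C | intermediate
18 | (4E,8R)-8,9-epoxy-N-methoxy-N,5,9-trimethyldec-4-enamide | CON(C)C(=O)CC/C=C(\C)CC[C@H]1OC1(C)C | intermediate (not isolated)
19 | (4R,5R,8R)-4,5:8,9-diepoxy-N-methoxy-N,5,9-trimethyldecanamide | CON(C)C(=O)CC[C@H]1O[C@]1(C)CC[C@H]1OC1(C)C | intermediate
20 | allylmagnesium bromide | C=CC[Mg]Br | starting material
21 | bromomagnesium hemiaminal chelate, the tetrahedral adduct of 19 and 20 | C=CCC(O[Mg]Br)(N(C)OC)CC[C@H]1O[C@]1(C)CC[C@H]1OC1(C)C | intermediate (not isolated)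
22 | (7R,8R,11R)-7,8:11,12-diepoxy-8,12-dimethyltridec-1-en-4-one | C=CCC(=O)CC[C@H]1O[C@]1(C)CC[C@H]1OC1(C)C | intermediate
23 | potassium (3Z)-dienolate of 22 | C=C/C=C(\O[K])CC[C@H]1O[C@]1(C)CC[C@H]1OC1(C)C | intermediate (not isolated)
24 | (3Z,7R,8R,11R)-4-[(tert-butyldimethylsilyl)oxy]-7,8:11,12-diepoxy-8,12-dimethyltrideca-1,3-diene | C=C/C=C(\O[Si](C)(C)C(C)(C)C)CC[C@H]1O[C@]1(C)CC[C@H]1OC1(C)C | intermediate
25 | (3R,5aR,6R,9aR)-6-ethenyl-2,2,5a-trimethyl-3-[(trimethylsilyl)oxy]octahydro-1-benzoxepin-7(2H)-one | C[Si](C)(C)O[C@@H]1CC[C@]2(C)[C@@H](C=C)C(=O)CC[C@H]2OC1(C)C | intermediate (not isolated)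
26 | (3R,5aR,6R,9aR)-6-ethenyl-3-hydroxy-2,2,5a-trimethyloctahydro-1-benzoxepin-7(2H)-one | O[C@@H]1CC[C@]2(C)[C@@H](C=C)C(=O)CC[C@H]2OC1(C)C | intermediate
27 | (3R,5aR,6R,7S,9aR)-6-ethenyl-2,2,5a,7-tetramethyldecahydro-1-benzoxepine-3,7-diol | O[C@@H]1CC[C@]2(C)[C@@H](C=C)[C@@](C)(O)CC[C@H]2OC1(C)C | intermediate
28 | 2-[(3R,5aR,6R,7S,9aR)-3,7-bis(bromomagnesiooxy)-2,2,5a,7-tetramethyldecahydro-1-benzoxepin-6-yl]ethylmagnesium bromide | Br[Mg]O[C@@H]1CC[C@]2(C)[C@@H](CC[Mg]Br)[C@@](C)(O[Mg]Br)CC[C@H]2OC1(C)C | intermediate (not isolated)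
29 | (3R,5aR,6R,7S,9aR)-6-{2-[(1R,3aR,8aR)-1,5-dihydroxy-1,4,4,6-tetramethyl-1,2,3,3a,4,5,8,8a-octahydroazulen-5-yl]ethyl}-2,2,5a,7-tetramethyldecahydro-1-benzoxepine-3,7-diol, C5′ not controlled | O[C@@H]1CC[C@]2(C)[C@@H](CCC3(O)C(C)=CC[C@@H]4[C@@H](CC[C@@]4(C)O)C3(C)C)[C@@](C)(O)CC[C@H]2OC1(C)C | intermediate
30 | 3-acetate of 29 | CC(=O)O[C@@H]1CC[C@]2(C)[C@@H](CCC3(O)C(C)=CC[C@@H]4[C@@H](CC[C@@]4(C)O)C3(C)C)[C@@](C)(O)CC[C@H]2OC1(C)C | intermediate
31 | (3R,5aR,6R,7S,9aR)-7-hydroxy-6-{2-[(1R,3aR,8aR)-1-hydroxy-1,4,4,6-tetramethyl-7-oxo-1,2,3,3a,4,7,8,8a-octahydroazulen-5-yl]ethyl}-2,2,5a,7-tetramethyldecahydro-1-benzoxepin-3-yl acetate | CC(=O)O[C@@H]1CC[C@]2(C)[C@@H](CCC3=C(C)C(=O)C[C@@H]4[C@@H](CC[C@@]4(C)O)C3(C)C)[C@@](C)(O)CC[C@H]2OC1(C)C | intermediate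
32 | (3R,5aR,6R,7S,9aR)-6-{2-[(1R,3aR,7R,8aR)-1,7-dihydroxy-1,4,4,6-tetramethyl-1,2,3,3a,4,7,8,8a-octahydroazulen-5-yl]ethyl}-7-hydroxy-2,2,5a,7-tetramethyldecahydro-1-benzoxepin-3-yl acetate | CC(=O)O[C@@H]1CC[C@]2(C)[C@@H](CCC3=C(C)[C@H](O)C[C@@H]4[C@@H](CC[C@@]4(C)O)C3(C)C)[C@@](C)(O)CC[C@H]2OC1(C)C | target

## Step count and risks

Total: 16 steps. Longest linear sequence: 10 steps (steps 1–6, then 13–16; the branch 7–12, then 13–16, is equally long).

Steps most likely to fail:

1. Step 6, the vinylogous ketyl closure: the dienone may be reduced or dimerise before the ring closes. Fallback: join the fragments first, so that the ketyl meets an ordinary enone β-carbon. It sets out from 10. Grignard reagent 28 (made from 27 as in step 13) is added to the ketone of 10 with LaCl3·2LiCl in THF to give the dienyl carbinol F1. Ac2O/pyridine gives its 3-acetate F2, and pyridinium chlorochromate transposes and oxidises this to the cross-conjugated dienone F3. PdCl2/CuCl/O2 converts the butenyl chain into the methyl ketone F4. SmI2/HMPA then effects a conventional 5-exo ketyl–enone cyclisation onto the β-carbon, and protonation of the enolate brings the route back at 31.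

2. Step 13, the fragment union: hydromagnesiation next to two quaternary carbons, or addition to the hindered ketone, may stall. Fallback: generate the carbanion by reductive lithiation instead of hydrometalation. It sets out from 27. Radical anti-Markovnikov addition of thiophenol (AIBN, 80 °C) gives the phenyl sulfide F5. After deprotonation of both hydroxyls with n-BuLi, lithium 4,4′-di-tert-butylbiphenylide (THF, −78 °C) cleaves the C–S bond to give the trilithio species F6. This is transmetalated with CeCl3 and added to 13 (hydroxyl deprotonated beforehand), and the route is rejoined at 29.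

3. Step 4, the double IBX dehydrogenation: the second, γ,δ-dehydrogenation may stop at the enone. Fallback: two Saegusa–Ito oxidations. It sets out from 8. LiN(i-Pr)2/Me3SiCl gives the trimethylsilyl enol ether F7, and Pd(OAc)2 in MeCN gives enone 9, now isolated. A second LiN(i-Pr)2/Me3SiCl treatment (γ-deprotonation is the only possibility) gives the silyl dienol ether F8, and Pd(OAc)2 again gives the dienone, rejoining the route at 10.

Further compounds

F1 | step 6 | (3R,5aR,6R,7S,9aR)-6-{2-[(6R)-6-(but-3-en-1-yl)-1-hydroxy-2,7,7-trimethylcyclohepta-2,4-dien-1-yl]ethyl}-2,2,5a,7-tetramethyldecahydro-1-benzoxepine-3,7-diol | O[C@@H]1CC[C@]2(C)[C@@H](CCC3(O)C(C)=CC=C[C@@H](CCC=C)C3(C)C)[C@@](C)(O)CC[C@H]2OC1(C)C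
F2 | step 6 | 3-acetate of F1 | CC(=O)O[C@@H]1CC[C@]2(C)[C@@H](CCC3(O)C(C)=CC=C[C@@H](CCC=C)C3(C)C)[C@@](C)(O)CC[C@H]2OC1(C)C
F3 | step 6 | (3R,5aR,6R,7S,9aR)-6-{2-[(6R)-6-(but-3-en-1-yl)-2,7,7-trimethyl-3-oxocyclohepta-1,4-dien-1-yl]ethyl}-7-hydroxy-2,2,5a,7-tetramethyldecahydro-1-benzoxepin-3-yl acetate | CC(=O)O[C@@H]1CC[C@]2(C)[C@@H](CCC3=C(C)C(=O)C=C[C@@H](CCC=C)C3(C)C)[C@@](C)(O)CC[C@H]2OC1(C)C
F4 | step 6 | (3R,5aR,6R,7S,9aR)-7-hydroxy-2,2,5a,7-tetramethyl-6-{2-[(6R)-2,7,7-trimethyl-3-oxo-6-(3-oxobutyl)cyclohepta-1,4-dien-1-yl]ethyl}decahydro-1-benzoxepin-3-yl acetate | CC(=O)O[C@@H]1CC[C@]2(C)[C@@H](CCC3=C(C)C(=O)C=C[C@@H](CCC(C)=O)C3(C)C)[C@@](C)(O)CC[C@H]2OC1(C)C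
F5 | step 13 | (3R,5aR,6R,7S,9aR)-2,2,5a,7-tetramethyl-6-[2-(phenylsulfanyl)ethyl]decahydro-1-benzoxepine-3,7-diol | O[C@@H]1CC[C@]2(C)[C@@H](CCSc3ccccc3)[C@@](C)(O)CC[C@H]2OC1(C)C
F6 | step 13 | trilithio derivative: 2-[(3R,5aR,6R,7S,9aR)-3,7-bis(lithiooxy)-2,2,5a,7-tetramethyldecahydro-1-benzoxepin-6-yl]ethyllithium | [Li]O[C@@H]1CC[C@]2(C)[C@@H](CC[Li])[C@@](C)(O[Li])CC[C@H]2OC1(C)C
F7 | step 4 | {[(6S)-6-(but-3-en-1-yl)-2,7,7-trimethylcyclohept-1-en-1-yl]oxy}trimethylsilane | C[Si](C)(C)OC1=C(C)CCC[C@@H](CCC=C)C1(C)C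
F8 | step 4 | {[(6R)-6-(but-3-en-1-yl)-2,7,7-trimethylcyclohepta-1,3-dien-1-yl]oxy}trimethylsilane | C[Si](C)(C)OC1=C(C)C=CC[C@@H](CCC=C)C1(C)C
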